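**Assumption:** compound numbers go to skeletal building blocks, intermediates and the target; ordinary reagents are named with SMILES inside each step. Cembrane numbering is used for atom labels (C1/C14 = ring-fusion carbons, C15–C17 = methylene-lactone carbons). The route is a paper design and has not been run.

## Retrosynthetic overview

1. Eupalmerin acetate (19) comes from the 13-hydroxy lactone 18 by acetylation.
2. Key step: 18 comes from the open-chain α-hydroxy aldehyde / (Z)-2-(bromomethyl)enoate 17 by one chelation-controlled intramolecular indium Barbier allylation. It forms C1–C14, closes the 14-membered carbocycle, sets C1 and C14, and the γ-lactone then closes onto the new C14–O.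
3. 17 comes from the allyl-epoxide diol 14 by cross-metathesis with methyl 2-(bromomethyl)acrylate and selective primary-alcohol oxidation.
4. 14 comes from a C9–C10 Cu-catalysed sp3–sp3 coupling of a C10–C14 Grignard (C12/C13 from Brown (Z)-crotylboration) with a C1–C9 epoxy allylic bromide (C3/C4 from Sharpless epoxidation of geraniol).
5. Ring order: epoxide (step 1), then carbocycle and lactone together (step 13). Avoided: RCM/NHK macrocyclisation remote from the stereocentres with separate lactone construction and late epoxidation.

## Forward route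

**Step 1**
Reactants: 1, geraniol
Product: 2, (2R,3R)-2,3-epoxygeraniol, i.e. [(2R,3R)-3-methyl-3-(4-methylpent-3-en-1-yl)oxiran-2-yl]methanol
Conditions: Ti(OiPr)4 (5 mol %), D-(−)-DET (7 mol %), t-BuOOH, 4 Å MS, CH2Cl2, −20 °C
Reagents that add atoms: tert-butyl hydroperoxide, CC(C)(C)OO (epoxide O)
Why: Sharpless asymmetric epoxidation touches only the allylic-alcohol alkene; D-(−)-tartrate gives the (2R,3R) epoxide (L-(+) gives 2S,3S), which sets C3 and C4 of the target.

**Step 2**
Reactants: 2
Product: 3, [(2R,3R)-3-methyl-3-(4-methylpent-3-en-1-yl)oxiran-2-yl]methyl trifluoromethanesulfonate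
Conditions: Tf2O, 2,6-lutidine, CH2Cl2, −78 °C; cold work-up, used crude
Reagents that add atoms: triflic anhydride, O=S(=O)(OS(=O)(=O)C(F)(F)F)C(F)(F)F
Why: O-sulfonylation of the primary alcohol gives a leaving group at C2 that is far more reactive than the hindered trisubstituted epoxide; no stereocentre is touched.

**Step 3**
Reactants: 3; 4, vinylmagnesium bromide
Product: 5, (2R,3R)-2-methyl-2-(4-methylpent-3-en-1-yl)-3-(prop-2-en-1-yl)oxirane
Conditions: 4 (1.5 equiv), CuI (10 mol %), THF/Et2O, −78 → −40 °C
Reagents that add atoms: none other than reactant 4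
Why: Cu-catalysed Grignard displacement of a primary triflate (SN2 at C2) is much faster than opening of the trisubstituted epoxide and forms C1–C2; the epoxide stereocentres are spectators.

**Step 4**
Reactants: 5
Product: 6, (2E)-2-methyl-5-[(2R,3R)-2-methyl-3-(prop-2-en-1-yl)oxiran-2-yl]pent-2-en-1-ol
Conditions: SeO2 (0.3 equiv), t-BuOOH, CH2Cl2, 0 °C → rt (no acid additive); then NaBH4, MeOH, 0 °C to return over-oxidised enal
Reagents that add atoms: selenium dioxide, O=[Se]=O, with tert-butyl hydroperoxide, CC(C)(C)OO (allylic O)
Why: Sharpless SeO2 allylic oxidation (ene/[2,3] shift) oxidises the (E)-methyl of the trisubstituted alkene E-selectively; the monosubstituted alkene and the epoxide react far more slowly under acid-free conditions.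

**Step 5**
Reactants: 6
Product: 7, (2R,3R)-2-[(3E)-5-bromo-4-methylpent-3-en-1-yl]-2-methyl-3-(prop-2-en-1-yl)oxirane
Conditions: MsCl, Et3N, THF, −40 °C; then LiBr, 0 °C
Reagents that add atoms: lithium bromide, [Li+].[Br-]
Why: Mesylation followed by SN2 bromide exchange converts the primary allylic alcohol to the bromide without allylic transposition and without opening the epoxide.

**Step 6**
Reactants: 8, (tert-butyldimethylsilyloxy)acetaldehyde; 9, cis-2-butene
Product: 10, (2R,3S)-1-[(tert-butyldimethylsilyl)oxy]-3-methylpent-4-en-2-ol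
Conditions: 9, n-BuLi, KOt-Bu, THF, −78 → −45 °C; (+)-Ipc2BOMe, −78 °C; BF3·OEt2; then 8, −78 °C; NaOH/H2O2 work-up
Reagents that add atoms: none other than reactant 9
Why: Brown asymmetric (Z)-crotylboration through a closed chair transition state gives the syn Me/OH pair; the (+)-Ipc2B reagent (from (−)-α-pinene) attacks the Re face of the aldehyde, setting C13 (R) and C12 (S).

**Step 7**
Reactants: 10
Product: 11, (3S,4R)-4,5-bis[(tert-butyldimethylsilyl)oxy]-3-methylpent-1-ene
Conditions: TBSOTf, 2,6-lutidine, CH2Cl2, −78 → 0 °C
Reagents that add atoms: TBS triflate, CC(C)(C)[Si](C)(C)OS(=O)(=O)C(F)(F)F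
Why: Silylation of the secondary alcohol under non-basic conditions avoids silyl migration and gives a diol mask that is removed later in one fluoride step.

**Step 8**
Reactants: 11
Product: 12, (2R,3S)-1,2-bis[(tert-butyldimethylsilyl)oxy]-5-iodo-3-methylpentane
Conditions: Cp2Zr(H)Cl, THF, rt; then I2, 0 °C
Reagents that add atoms: iodine, II
Why: Schwartz hydrozirconation of the terminal alkene is anti-Markovnikov and iodinolysis of the primary C–Zr bond gives the primary iodide directly; the allylic C12 stereocentre is not involved.

**Step 9**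
Reactants: 12; 7
Product: 13, (2R,3R)-2-[(3E,8S,9R)-9,10-bis{[tert-butyl(dimethyl)silyl]oxy}-4,8-dimethyldec-3-en-1-yl]-2-methyl-3-(prop-2-en-1-yl)oxirane
Conditions: 12, t-BuLi (2.1 equiv), Et2O, −78 °C; MgBr2·OEt2; then 7, Li2CuCl4 (5 mol %), THF, −78 → −20 °C
Reagents that add atoms: none
Why: Kochi-type Cu-catalysed coupling of a primary alkyl Grignard with a primary allylic bromide is α-selective (SN2) with retention of the E alkene and forms C9–C10; at low temperature the hindered epoxide and the terminal alkene are inert.

**Step 10**
Reactants: 13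
Product: 14, (2R,3S,7E)-3,7-dimethyl-10-[(2R,3R)-2-methyl-3-(prop-2-en-1-yl)oxiran-2-yl]dec-7-ene-1,2-diol
Conditions: TBAF, THF, 0 °C → rt
Reagents that add atoms: none
Why: Fluoride removes both TBS ethers in one step; the diol is too remote from the epoxide for intramolecular opening.

**Step 11**
Reactants: 14; 15, methyl 2-(bromomethyl)acrylate
Product: 16, methyl (2Z)-2-(bromomethyl)-4-{(2R,3R)-3-[(3E,8S,9R)-9,10-dihydroxy-4,8-dimethyldec-3-en-1-yl]-3-methyloxiran-2-yl}but-2-enoate
Conditions: Hoveyda–Grubbs II (10 mol %), 15 (8 equiv), 1,4-benzoquinone (20 mol %), CH2Cl2, 40 °C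
Reagents that add atoms: none other than reactant 15
Why: Proposed new method: olefin cross-metathesis of a terminal alkene with a 2-substituted acrylate, the closest known case being cross-metathesis with methacrylates, which gives the trisubstituted enoate with the alkyl chain trans to the ester (here the Z bromide); Ru carbenes tolerate allylic bromides, free diols and epoxides, the C7=C8 alkene is a spectator, ring closure onto it is blocked by the trans epoxide, and benzoquinone suppresses alkene migration.

**Step 12**
Reactants: 16
Product: 17, methyl (2Z)-2-(bromomethyl)-4-{(2R,3R)-3-[(3E,8S,9R)-9-hydroxy-4,8-dimethyl-10-oxodec-3-en-1-yl]-3-methyloxiran-2-yl}but-2-enoate (α-hydroxy aldehyde, used crude)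
Conditions: TEMPO (20 mol %), PhI(OAc)2 (1.1 equiv), CH2Cl2, 0 °C → rt
Reagents that add atoms: none
Why: Oxoammonium (TEMPO) oxidation is selective for the primary over the secondary alcohol and stops at the aldehyde; the neutral conditions leave the allylic bromide, epoxide and alkenes untouched and do not epimerise C13.

**Step 13**
Reactants: 17
Product: 18, 13-O-deacetyl-eupalmerin, i.e. (1S,3R,4R,7E,12S,13R,14R)-3,4-epoxy-13-hydroxycembra-7,15(17)-dien-16,14-olide
Conditions: In powder (5 equiv), THF/H2O 1:1, slow addition of 17 to 2 mM final concentration, rt; then 2-hydroxypyridine (cat.), PhMe, 50 °C if lactonisation is incomplete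
Reagents that add atoms: none (Br and MeOH are lost)
Why: Proposed new method: an intramolecular Barbier allylation in which the allylindium formed from the bromide adds through its γ-carbon (C1) to the C14 aldehyde; the closest known reactions are Cr(II)- and Zn-mediated macrocyclising allyl bromide–aldehyde additions and intermolecular aqueous indium additions of 2-(bromomethyl)acrylates to unprotected α-hydroxy aldehydes. Indium chelation between C13–OH and C14=O directs attack anti to the C12 chain (13,14-syn), the (Z)-γ-substituted allylindium reacts through a chair six-membered transition state (14,1-syn, hence the cis-fused lactone), and the C14 alkoxide closes the favoured γ-lactone in preference to the δ-lactone from C13–OH.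

**Step 14**
Reactants: 18
Product: 19, eupalmerin acetate
Conditions: Ac2O, pyridine, DMAP (cat.), CH2Cl2, 0 °C
Reagents that add atoms: acetic anhydride, CC(=O)OC(C)=O
Why: Standard DMAP-catalysed acetylation of the only free hydroxyl (C13) at low temperature, which avoids translactonisation and leaves the epoxide and α-methylene lactone intact.

## Compound list

1 | geraniol | CC(C)=CCC/C(C)=C/CO | starting material
2 | (2R,3R)-2,3-epoxygeraniol | CC(C)=CCC[C@@]1(C)O[C@@H]1CO | intermediate
3 | epoxygeranyl triflate | CC(C)=CCC[C@@]1(C)O[C@@H]1COS(=O)(=O)C(F)(F)F | intermediate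
4 | vinylmagnesium bromide | C=C[Mg]Br | starting material
5 | (2R,3R)-2-methyl-2-(4-methylpent-3-en-1-yl)-3-allyloxirane | CC(C)=CCC[C@@]1(C)O[C@@H]1CC=C | intermediate
6 | (2E)-2-methyl-5-[(2R,3R)-2-methyl-3-allyloxiran-2-yl]pent-2-en-1-ol | OC/C(C)=C/CC[C@@]1(C)O[C@@H]1CC=C | intermediate
7 | (2R,3R)-2-[(3E)-5-bromo-4-methylpent-3-en-1-yl]-2-methyl-3-allyloxirane | BrC/C(C)=C/CC[C@@]1(C)O[C@@H]1CC=C | intermediate
8 | (tert-butyldimethylsilyloxy)acetaldehyde | CC(C)(C)[Si](C)(C)OCC=O | starting material
9 | cis-2-butene | C/C=C\C | starting material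
10 | (2R,3S)-1-(TBS-oxy)-3-methylpent-4-en-2-ol | CC(C)(C)[Si](C)(C)OC[C@H](O)[C@@H](C)C=C | intermediate
11 | (3S,4R)-4,5-bis(TBS-oxy)-3-methylpent-1-ene | CC(C)(C)[Si](C)(C)OC[C@H](O[Si](C)(C)C(C)(C)C)[C@@H](C)C=C | intermediate
12 | (2R,3S)-1,2-bis(TBS-oxy)-5-iodo-3-methylpentane | CC(C)(C)[Si](C)(C)OC[C@H](O[Si](C)(C)C(C)(C)C)[C@@H](C)CCI | intermediate
13 | coupled bis-TBS allyl epoxide (C1–C14 chain) | CC(C)(C)[Si](C)(C)OC[C@H](O[Si](C)(C)C(C)(C)C)[C@@H](C)CCC/C(C)=C/CC[C@@]1(C)O[C@@H]1CC=C | intermediate
14 | (2R,3S,7E)-3,7-dimethyl-10-[(2R,3R)-2-methyl-3-allyloxiran-2-yl]dec-7-ene-1,2-diol | OC[C@H](O)[C@@H](C)CCC/C(C)=C/CC[C@@]1(C)O[C@@H]1CC=C | intermediate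
15 | methyl 2-(bromomethyl)acrylate | C=C(CBr)C(=O)OC | starting material
16 | (Z)-2-(bromomethyl)enoate diol | OC[C@H](O)[C@@H](C)CCC/C(C)=C/CC[C@@]1(C)O[C@@H]1C/C=C(\CBr)C(=O)OC | intermediate
17 | open-chain α-hydroxy aldehyde / (Z)-2-(bromomethyl)enoate | O=C[C@H](O)[C@@H](C)CCC/C(C)=C/CC[C@@]1(C)O[C@@H]1C/C=C(\CBr)C(=O)OC | intermediate
18 | 13-O-deacetyl-eupalmerin | C=C1C(=O)O[C@H]2[C@H](O)[C@@H](C)CCC/C(C)=C/CC[C@@]3(C)O[C@@H]3C[C@@H]12 | intermediate
19 | eupalmerin acetate | C=C1C(=O)O[C@H]2[C@H](OC(C)=O)[C@@H](C)CCC/C(C)=C/CC[C@@]3(C)O[C@@H]3C[C@@H]12 | target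

## Summary

Total steps: 14. Longest linear sequence: 11 (geraniol 1 → 19 via steps 1–5 and 9–14); the second fragment (8 → 12) takes 3 steps before convergence.

Three steps most likely to fail:

1. **Step 13, macrocyclising indium allylation.** Risks are oligomerisation, protodebromination and wrong facial or simple diastereoselectivity within the ring.
 Fallback: run the same chelation-controlled indium allylation intermolecularly on truncated partners, where no dilution is needed, to make the lactone first. Then close the 14-membered ring at C7=C8 by ring-closing metathesis of isopropenyl and terminal-alkene termini, accepting E/Z separation.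

2. **Step 11, cross-metathesis with methyl 2-(bromomethyl)acrylate.** Risks are low conversion to the trisubstituted alkene and alkene migration toward the epoxide.
 Fallback: build the enoate from an alkyne. Displace triflate 3 with lithiated THP-protected propargyl alcohol, hydrostannylate under Pd catalysis (tin α to the CH2O group), exchange Sn for I, carry out Pd/CO/MeOH carbonylation, and convert the alcohol to the bromide. This gives the same (Z)-2-(bromomethyl)enoate without metathesis.

3. **Step 12, selective oxidation of the 1,2-diol to the α-hydroxy aldehyde.** Risks are glycol cleavage and dimerisation or epimerisation of the aldehyde.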